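Labels used throughout (a local numbering): C1 spiro carbon; C2 CH bridgehead; C3, C4 the CH2 groups of ring B; C5=C6 the tetrasubstituted alkene; C7 quaternary bridgehead; C8 CH2; C9 CH(CO2H); C10 CH; C11, C12 the CH2 groups of ring D; C13 (on C7) and C14 (on C2) the two NCH2 carbons; C15 the OCH2 carbon; C16, C17, C18 the other carbons of ring E (C18 bears the isopropyl group); C19 the carboxyl carbon. Rings: A piperidine (N, C13, C7, C1, C2, C14); B cycloheptene (C1 to C7); C cyclopentane (C6, C7, C8, C9, C10); D cyclopentene (C5, C6, C10, C11, C12); E dihydropyran (O, C15, C1, C16, C17, C18).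

Assumption: the sense of induction of the chiral catalyst in step 11 follows the usual models; in steps 2 and 11 both antipodes of each catalyst are available and the one that gives the drawn configuration is meant. Absolute configuration is carried by the SMILES strings; names give relative configuration with the labels above. Centres that the next step destroys (C1 and C16 in 24 and 25, the alkene geometry of 26) are left unspecified.

## Structural features

Rings A and B share the unit C7–C1–C2 and form a 3-azabicyclo[4.3.1]decene whose one-carbon bridge C1 is also the spiro atom of the 6-isopropyl-3,4-dihydro-2H-pyran ring E. The tetrasubstituted C5=C6 alkene belongs to rings B and D, and C6–C10 is the fusion bond to ring C, which carries the carboxyl group on C9. There are five stereocentres: C2, C1 and C7 are contiguous, C1 and C7 are both quaternary and bonded to each other, and C9/C10 sit across ring C. C16 lies on the side of the CH2–N–CH2 bridge and C15 over ring B; H9, H10 and C13 are on one face of ring C, while C1, C11 and the carboxyl group are on the other. Fragile points are the cyclic enol ether (aqueous acid), the amino acid zwitterion, and C9, whose carboxyl group is cis to both neighbours and may epimerise under base. The real difficulty is the C1–C7 bond between two quaternary stereocentres inside the bridged bicycle, next to the tetrasubstituted alkene. The key step exploits the array C15–C1–C7–C6=C5: with C15 at the carboxyl level it is the retron of an ester enolate Claisen rearrangement, and because C1 and C5 are already tied by C2–C3–C4, the ester can be a seven-membered lactone spiro-fused at C5.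

## Logic of the disconnections

In 33 the O–C18 bond of ring E is cut. The enol ether is the most acid-sensitive group and is made last, from the δ-hydroxy ketone 32, which is 33 plus water. The forward step must dehydrate under anhydrous acid in the presence of the ammonium carboxylate.

In 32 the N–C14 bond of ring A is cut, giving the amino aldehyde 31. All acid-labile groups of 30 (carbamate, tert-butyl ester, acetal, ketal) fall in one acid treatment to release 31. The ring can only close if C13 and C14 are cis on ring B, which steps 11 and 16 must secure.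

30 comes from 29 by lowering C15 from the carboxyl to the alcohol level. The reduction must single out a free acid next to a tert-butyl ester.

In 29 the C1–C7 bond is cut and O–C5 reconnected, leading through 28 and 27 to the spiro lactone 26. In one sentence: the route is a reductive Ireland–Claisen ring contraction of a seven-membered spiro lactone on a bicyclo[3.3.0]octene. This single cut removes ring B, both quaternary centres and the C5=C6 alkene, and leaves a lactone with only C2, C5, C9 and C10 as stereocentres. It demands a silyl ketene acetal made without base and a [3,3] shift that outruns ionisation of the tertiary allylic C5–O bond.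

In 26 the exocyclic C1=C16 bond is cut to the lactone 19 and the aldehyde 22 (via 24). This brings in all of C16–C18 and the isopropyl group and makes the later enolate by hydride addition instead of deprotonation. It demands enolisation of the lactone CH2 only.

19 comes from 18 by adding hydride to C2, and 18 from the acrylate 17 by ring-closing metathesis across C1=C2. The conjugate reduction must deliver hydrogen to the lactone face remote from the C13 arm.

In 17 the C5–C4 bond and the ester C–O bond are cut to the enone 10, the bromide 14 and acryloyl chloride. The addition must occur from the face of ring D that carries H10.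

10 goes back through 8 and 7 to the acid 6 by functional group changes at C13 and C19.

In 6 the C6=C7 alkene is traced to loss of HBr and the C13/C19 carbonyls to cleavage of the C13=C19 bond of the norbornene 4, which is the Diels–Alder adduct of 2 and 3 (2 from 1). The cycloaddition sets C9 and C10 and, by its regiochemistry, decides which bridgehead receives the carboxyl and which the formyl group.

14 is traced through 13 to 11, and 22 through 21 to 20.

## Other disconnections considered

Alternative 1: the first idea is to cut C3–C4 of ring B. The forward key step is ring-closing metathesis of the divinyl compound A1 to the cycloheptadiene A2, then hydrogenation of C3=C4. The metathesis only closes a ring. A1 must already hold the C1–C7 bond between two quaternary carbons, which would have to come from an intermolecular alkylation of a fully substituted enolate at a fully substituted allylic carbon with no element of stereocontrol. A2 also needs chemoselective reduction of one alkene of a conjugated diene. The chosen plan forms C1–C7 and ring B in the same event.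

Alternative 2: cut C7–C13, C2–C14 and both C–N bonds. The forward key step is a four-component double Mannich reaction of the tricyclic ketone A3 with methylamine and two formaldehyde units to give the bridged amino ketone A4. This builds ring A in one operation, but C7 becomes quaternary through a dienol whose facial bias comes only from the remote C9 ester, and attack at C5 competes. C1 is left as a ketone flanked by quaternary C7; turning it into the spiro centre with the correct face would take several steps with no control element. The chosen plan sets C1 and C7 together and in a fixed relation.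

Alternative 3: cut O–C15 and C16–C1 of ring E. The forward key step is an inverse-demand hetero-Diels–Alder reaction of 4-methylpent-1-en-3-one with the enol ether A5 (from A4) to give the 2-methoxydihydropyran A6. A5 is a β,β-disubstituted enol ether at a neopentyl position and a poor dienophile, and nothing fixes the face at C1. The anomeric methoxy group of A6 would have to be removed by ionic reduction, which the ring enol ether would not survive. In the chosen plan C15 arrives at the carboxyl level and C1 is fixed by the rearrangement.

Key step: step 16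

## Steps

Step 1
Reactants: 1 cyclopent-2-en-1-one
Product: 2 2-(triisopropylsilyloxy)cyclopenta-1,3-diene
Conditions: TIPSOTf, Et3N, CH2Cl2, 0 °C; used at once, kept cold
Reagents that add atoms: triisopropylsilyl trifluoromethanesulfonate, CC(C)[Si](OS(=O)(=O)C(F)(F)F)(C(C)C)C(C)C
Why: Soft enolisation of an enone; O-silylation and loss of the α′ proton should give the cross-conjugated 2-silyloxydiene, and no stereocentre is formed.

Step 2
Reactants: 2 2-(triisopropylsilyloxy)cyclopenta-1,3-diene; 3 2-bromocyclopent-2-en-1-one
Product: 4 endo-2-bromo-8-(triisopropylsilyloxy)tricyclo[5.2.1.0(2,6)]dec-8-en-3-one (cyclopentanone ring syn to the C8=C9 bridge)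
Conditions: diphenylprolinol-derived B-(o-tolyl)oxazaborolidine·HNTf2 (20 mol %; the enantiomer that delivers 4), CH2Cl2, −78 to −40 °C
Reagents that add atoms: none
Why: Catalytic asymmetric Diels–Alder reaction with a cationic oxazaborolidine as chiral Lewis acid. The endo rule puts ring D under the silyloxy-alkene bridge, which fixes C9 relative to C10, and the catalyst fixes the absolute sense. The silyloxy carbon ends para to the carbonyl-bearing carbon, so the future C19 sits on the bridgehead next to C10 and the future C13 on the one next to the C–Br carbon.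

Step 3
Reactants: 4 the Diels–Alder adduct
Product: 6 2-formyl-8-oxobicyclo[3.3.0]oct-1-ene-4-carboxylic acid (H9 and H10 cis), via triisopropylsilyl 1-bromo-2-formyl-8-oxobicyclo[3.3.0]octane-4-carboxylate 5 (not isolated)
Conditions: O3, CH2Cl2/MeOH, −78 °C; Me2S; then Et3N, 0 °C; aqueous work-up at pH 4
Reagents that add atoms: ozone, [O-][O+]=O
Why: Ozonolysis of the only alkene, a silyl enol ether, gives a silyl ester at C19 and an aldehyde at C13. The C7–H is now α to the aldehyde, so Et3N should expel bromide from C6 by an E1cB elimination and place the alkene at C6=C7 and nowhere else; the silyl ester hydrolyses on work-up.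

Step 4
Reactants: 6 the enal acid
Product: 7 tert-butyl 2-formyl-8-oxobicyclo[3.3.0]oct-1-ene-4-carboxylate (H9 and H10 cis)
Conditions: tert-butyl 2,2,2-trichloroacetimidate, CH2Cl2/cyclohexane, rt
Reagents that add atoms: tert-butyl 2,2,2-trichloroacetimidate, CC(C)(C)OC(=N)C(Cl)(Cl)Cl
Why: Neutral esterification with an imidate leaves the ene-dicarbonyl unit alone; the bulky ester later shields C9–H from bases and falls in the acid step 18.

Step 5
Reactants: 7 the enal ester
Product: 8 tert-butyl 2-(hydroxymethyl)-8-oxobicyclo[3.3.0]oct-1-ene-4-carboxylate (H9 and H10 cis)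
Conditions: NaBH4 (0.3 equiv), CH2Cl2/MeOH, −78 °C
Reagents that add atoms: none
Why: Borohydride at low temperature should reduce the aldehyde much faster than the hindered, cross-conjugated ketone; the allylic alcohol is used directly.

Step 6
Reactants: 8 the allylic alcohol
Product: 10 tert-butyl 2-{[(tert-butoxycarbonyl)(methyl)amino]methyl}-8-oxobicyclo[3.3.0]oct-1-ene-4-carboxylate (H9 and H10 cis), via allylic methanesulfonate 9 (not isolated)
Conditions: MsCl, Et3N, CH2Cl2, −30 °C; then KN(Me)Boc (from MeNHBoc and KN(SiMe3)2), THF, −30 to 0 °C
Reagents that add atoms: tert-butyl N-methylcarbamate, CNC(=O)OC(C)(C)C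
Why: SN2 displacement of a primary allylic mesylate by a carbamate anion; putting nitrogen on as a carbamate avoids a free amine, which would close onto the cis ketone at C5.

Step 7
Reactants: 11 2-bromo-3,3-diethoxyprop-1-ene
Product: 13 3-(diethoxymethyl)but-3-en-1-ol, via (3,3-diethoxyprop-1-en-2-yl)lithium 12 (not isolated)
Conditions: t-BuLi (2 equiv), Et2O, −78 °C; oxirane, −78 to 0 °C; H2O
Reagents that add atoms: oxirane, C1CO1
Why: Bromine–lithium exchange gives the α-acrolein anion equivalent, which opens the epoxide to give C3 and C4.

Step 8
Reactants: 13 3-(diethoxymethyl)but-3-en-1-ol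
Product: 14 4-bromo-2-(diethoxymethyl)but-1-ene
Conditions: CBr4, PPh3, 2,6-lutidine, CH2Cl2, 0 °C
Reagents that add atoms: tetrabromomethane, BrC(Br)(Br)Br
Why: Appel bromination of a primary alcohol; the buffer protects the acetal.

Step 9
Reactants: 14 4-bromo-2-(diethoxymethyl)but-1-ene; 10 the enone carbamate
Product: 17 tert-butyl 8-(acryloyloxy)-2-{[(tert-butoxycarbonyl)(methyl)amino]methyl}-8-[3-(diethoxymethyl)but-3-en-1-yl]bicyclo[3.3.0]oct-1-ene-4-carboxylate (acyloxy group on the face of ring D opposite H10; H9 and H10 cis), via Grignard reagent 15 (not isolated), via bromomagnesium alkoxide 16 (not isolated)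
Conditions: Mg, THF; then 10, LaCl3·2LiCl, THF, −78 °C; then acryloyl chloride, −78 to 0 °C
Reagents that add atoms: acryloyl chloride, C=CC(=O)Cl
Why: Lanthanide-assisted Grignard 1,2-addition to the enone (the β-carbon is fully substituted), with acylation of the alkoxide in the same flask. The reagent should approach C5 from the convex face that carries H10, away from the C9 ester, which puts the oxygen anti to H10 and sets C5.

Step 10
Reactants: 17 the tertiary acrylate
Product: 18 α,β-unsaturated spiro lactone O–C15(=O)–C1H=C2[CH(OEt)2]–C3H2–C4H2–C5, spiro at C5 of the bicyclo[3.3.0]octene of 10 (lactone O anti to H10)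
Conditions: second-generation Grubbs catalyst RuCl2(=CHPh)(PCy3)(H2IMes) (10 mol %), toluene (2 mM), 80 °C
Reagents that add atoms: none
Why: Ring-closing metathesis of an acrylate with a 1,1-disubstituted alkene gives the trisubstituted seven-membered lactone; the tetrasubstituted C6=C7 alkene is inert to the catalyst.

Step 11
Reactants: 18 the unsaturated spiro lactone
Product: 19 saturated spiro lactone with C2–H (C14 on the lactone face turned toward the C6/C13 arm; lactone O anti to H10)
Conditions: Cu(OAc)2 (5 mol %), (S)-DTBM-SEGPHOS (5.5 mol %), (EtO)2MeSiH, t-BuOH, THF, rt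
Reagents that add atoms: none
Why: Copper hydride-catalysed asymmetric conjugate reduction of a β,β-disubstituted unsaturated lactone. Hydride should reach C2 from the lactone face remote from the C13 carbamate arm, which leaves C14 syn to that arm as ring A needs; the ligand antipode is chosen to reinforce this bias.

Step 12
Reactants: 20 methyl 4-methyl-3-oxopentanoate
Product: 21 methyl 2-(2-isopropyl-1,3-dioxolan-2-yl)acetate
Conditions: ethane-1,2-diol, TsOH (cat.), benzene, reflux with azeotropic removal of water
Reagents that add atoms: ethane-1,2-diol, OCCO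
Why: Standard ketalisation of a β-keto ester; masks the future C18 ketone.

Step 13
Reactants: 21 the ketal ester
Product: 22 2-(2-isopropyl-1,3-dioxolan-2-yl)acetaldehyde
Conditions: i-Bu2AlH, CH2Cl2, −78 °C; aqueous sodium potassium tartrate
Reagents that add atoms: none
Why: Partial reduction of a methyl ester to the aldehyde at low temperature.

Step 14
Reactants: 19 the saturated spiro lactone; 22 the ketal aldehyde
Product: 24 aldol adduct with C1H–C16H(OH)–C17H2–C18(ketal)–isopropyl on the lactone (mixture at C1 and C16), via lithium enolate 23 (not isolated)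
Conditions: LiN(i-Pr)2 (1.05 equiv), THF, −78 °C; then 22; AcOH
Reagents that add atoms: none
Why: Kinetic deprotonation should take the unhindered lactone CH2 in preference to the tertiary C9–H of the bulky tert-butyl ester; aldol addition to the aldehyde is faster than its enolisation at −78 °C.

Step 15
Reactants: 24 the aldol adduct
Product: 26 α-alkylidene spiro lactone with exocyclic C1=C16H–C17H2–C18(ketal)–isopropyl (alkene geometry not specified), via secondary methanesulfonate 25 (not isolated)
Conditions: MsCl, Et3N, CH2Cl2, 0 °C; then DBU, 0 °C, short contact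
Reagents that add atoms: none
Why: E1cB dehydration through the mesylate gives the conjugated exocyclic alkene; short contact with base limits migration of the double bond into the ring, which would erase C2.

Step 16
Reactants: 26 the α-alkylidene spiro lactone
Product: 29 ring-B carboxylic acid: cycloheptene (C1 to C7) with C15O2H and the C16–C18 ketal chain on C1, CH(OEt)2 on C2, CH2N(Me)Boc on C7, C5=C6 shared with ring D, tert-butyl ester on C9 (C16 and C14 cis to C13; C15 trans to C13; C1 on the face of ring C opposite H10), via dimethylphenylsilyl ketene acetal 27 (not isolated), via dimethylphenylsilyl ester 28 (not isolated)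
Conditions: [(Ph3P)CuH]6 (5 mol % Cu), PhMe2SiH (1.5 equiv), toluene, rt; then 100 °C; then MeOH/pH 7 buffer
Reagents that add atoms: none
Why: Copper hydride adds to C16 of the exocyclic enoate and σ-bond metathesis with the silane gives the O-silyl ketene acetal 27, whose C15=C1 bond is endocyclic, so its geometry is fixed (C2 cis to the ring oxygen). On heating, 27 undergoes a [3,3] shift in which C1–C7 forms as O–C5 breaks and the alkene moves to C5=C6, giving 28 and, after hydrolysis, 29. The closest known reactions are the Ireland–Claisen ring contraction of lactone silyl ketene acetals that bear an alkenyl group on the alkoxy carbon, and the reductive Ireland–Claisen rearrangement triggered by conjugate hydrosilylation of an acrylate. Ring B closes as a seven-membered carbocycle because C1 and C5, the 1,4-atoms of the six-atom array, are tied by C2–C3–C4; this bridge excludes the chair and leaves one boat transition state. C7 is set by suprafacial transfer from C5: the oxygen leaves from the face anti to H10 and C1 arrives on that face. C1 is set by the fixed ketene acetal geometry in the boat, where C16 eclipses C8 and C2 eclipses C13, so C16 ends cis and C15 trans to C13. C2 is not touched and places C14 cis to C13. The step needs 1,4-hydride addition to the alkylidene lactone only (the tert-butyl ester, carbamate and tetrasubstituted alkene do not react with copper hydride) and a [3,3] shift faster than ionisation of the tertiary allylic C–O bond, which the non-polar, base-free and acid-free medium favours.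

Step 17
Reactants: 29 the ring-B carboxylic acid
Product: 30 the corresponding primary alcohol (C15H2OH on C1; all other groups and configurations as in 29)
Conditions: BH3·SMe2, THF, 0 °C to rt; MeOH
Reagents that add atoms: none
Why: Borane reduces the free, hindered carboxylic acid through its acyloxyborane much faster than the tert-butyl ester or carbamate, and the tetrasubstituted alkene hydroborates only slowly.

Step 18
Reactants: 30 the primary alcohol
Product: 32 amino acid δ-hydroxy ketone: rings A to D complete, C1 bearing C15H2OH and C16H2–C17H2–C18(=O)–isopropyl, free CO2H on C9 (configurations as in the target), via amino aldehyde 31 (not isolated)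
Conditions: TFA/CH2Cl2/H2O (10:10:1), 0 °C to rt; evaporation; then NaBH(OAc)3, AcOH, ClCH2CH2Cl, rt
Reagents that add atoms: water, O
Why: Acid removes the carbamate and tert-butyl ester and hydrolyses the acetal and ketal; the secondary ammonium at C13 and the aldehyde at C14 are cis on ring B and should close to a six-membered iminium, which the triacetoxyborohydride reduces while leaving the ketone (intramolecular reductive amination). Only the cis arrangement can bridge, so this step also proofreads C2.

Step 19
Reactants: 32 the amino acid δ-hydroxy ketone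
Product: 33 CNP0237695.1, the target
Conditions: (+)-camphor-10-sulfonic acid (1.5 equiv), 4 Å molecular sieves, ClCH2CH2Cl, 60 °C; then Et3N; non-aqueous neutral work-up
Reagents that add atoms: none
Why: Acid-catalysed cyclodehydration of a δ-hydroxy ketone through the hemiketal and oxocarbenium ion should give the endocyclic six-membered enol ether; acid beyond one equivalent is needed because the amine takes the first, and no stereocentre changes.

## Compound list

1 | cyclopent-2-en-1-one | O=C1C=CCC1 | starting material
2 | 2-(triisopropylsilyloxy)cyclopenta-1,3-diene | CC(C)[Si](OC1=CCC=C1)(C(C)C)C(C)C | intermediate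
3 | 2-bromocyclopent-2-en-1-one | O=C1CCC=C1Br | starting material
4 | endo-2-bromo-8-(triisopropylsilyloxy)tricyclo[5.2.1.0(2,6)]dec-8-en-3-one | O=C1CC[C@H]2[C@]1(Br)[C@@H]1C[C@H]2C(O[Si](C(C)C)(C(C)C)C(C)C)=C1 | intermediate
5 | triisopropylsilyl 1-bromo-2-formyl-8-oxobicyclo[3.3.0]octane-4-carboxylate (all-cis substituents from the adduct) | O=C1CC[C@H]2[C@]1(Br)[C@@H](C=O)C[C@H]2C(=O)O[Si](C(C)C)(C(C)C)C(C)C | intermediate (not isolated)
6 | 2-formyl-8-oxobicyclo[3.3.0]oct-1-ene-4-carboxylic acid (H9, H10 cis) | O=C1CC[C@H]2C1=C(C=O)C[C@H]2C(=O)O | intermediate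
7 | tert-butyl 2-formyl-8-oxobicyclo[3.3.0]oct-1-ene-4-carboxylate (H9, H10 cis) | O=C1CC[C@H]2C1=C(C=O)C[C@H]2C(=O)OC(C)(C)C | intermediate
8 | tert-butyl 2-(hydroxymethyl)-8-oxobicyclo[3.3.0]oct-1-ene-4-carboxylate (H9, H10 cis) | O=C1CC[C@H]2C1=C(CO)C[C@H]2C(=O)OC(C)(C)C | intermediate
9 | methanesulfonate of 8 | O=C1CC[C@H]2C1=C(COS(C)(=O)=O)C[C@H]2C(=O)OC(C)(C)C | intermediate (not isolated)
10 | tert-butyl 2-{[(tert-butoxycarbonyl)(methyl)amino]methyl}-8-oxobicyclo[3.3.0]oct-1-ene-4-carboxylate (H9, H10 cis) | O=C1CC[C@H]2C1=C(CN(C)C(=O)OC(C)(C)C)C[C@H]2C(=O)OC(C)(C)C | intermediate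
11 | 2-bromo-3,3-diethoxyprop-1-ene | C=C(Br)C(OCC)OCC | starting material
12 | (3,3-diethoxyprop-1-en-2-yl)lithium | [Li]C(=C)C(OCC)OCC | intermediate (not isolated)
13 | 3-(diethoxymethyl)but-3-en-1-ol | OCCC(=C)C(OCC)OCC | intermediate
14 | 4-bromo-2-(diethoxymethyl)but-1-ene | BrCCC(=C)C(OCC)OCC | intermediate
15 | [3-(diethoxymethyl)but-3-en-1-yl]magnesium bromide | Br[Mg]CCC(=C)C(OCC)OCC | intermediate (not isolated)
16 | bromomagnesium alkoxide of the C5 tertiary alcohol (O anti to H10) | Br[Mg]O[C@]1(CCC(=C)C(OCC)OCC)CC[C@H]2C1=C(CN(C)C(=O)OC(C)(C)C)C[C@H]2C(=O)OC(C)(C)C | intermediate (not isolated)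
17 | tertiary acrylate at C5 (acyloxy anti to H10; H9, H10 cis) | C=CC(=O)O[C@]1(CCC(=C)C(OCC)OCC)CC[C@H]2C1=C(CN(C)C(=O)OC(C)(C)C)C[C@H]2C(=O)OC(C)(C)C | intermediate
18 | α,β-unsaturated spiro lactone (C1H=C2 bearing CH(OEt)2; lactone O anti to H10) | O=C1C=C(C(OCC)OCC)CC[C@@]2(O1)CC[C@H]3C2=C(CN(C)C(=O)OC(C)(C)C)C[C@H]3C(=O)OC(C)(C)C | intermediate
19 | saturated spiro lactone (C14 on the lactone face toward the C6/C13 arm) | O=C1C[C@@H](C(OCC)OCC)CC[C@@]2(O1)CC[C@H]3C2=C(CN(C)C(=O)OC(C)(C)C)C[C@H]3C(=O)OC(C)(C)C | intermediate
20 | methyl 4-methyl-3-oxopentanoate | CC(C)C(=O)CC(=O)OC | starting material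
21 | methyl 2-(2-isopropyl-1,3-dioxolan-2-yl)acetate | CC(C)C1(CC(=O)OC)OCCO1 | intermediate
22 | 2-(2-isopropyl-1,3-dioxolan-2-yl)acetaldehyde | CC(C)C1(CC=O)OCCO1 | intermediate
23 | lithium enolate of 19 | [Li]OC1=C[C@@H](C(OCC)OCC)CC[C@@]2(O1)CC[C@H]3C2=C(CN(C)C(=O)OC(C)(C)C)C[C@H]3C(=O)OC(C)(C)C | intermediate (not isolated)
24 | aldol adduct of 19 and 22 (C1 and C16 unspecified) | O=C1C(C(O)CC2(C(C)C)OCCO2)[C@@H](C(OCC)OCC)CC[C@@]3(O1)CC[C@H]4C3=C(CN(C)C(=O)OC(C)(C)C)C[C@H]4C(=O)OC(C)(C)C | intermediate
25 | methanesulfonate of 24 | O=C1C(C(OS(C)(=O)=O)CC2(C(C)C)OCCO2)[C@@H](C(OCC)OCC)CC[C@@]3(O1)CC[C@H]4C3=C(CN(C)C(=O)OC(C)(C)C)C[C@H]4C(=O)OC(C)(C)C | intermediate (not isolated)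
26 | α-alkylidene spiro lactone (exocyclic C1=C16; geometry unspecified) | O=C1C(=CCC2(C(C)C)OCCO2)[C@@H](C(OCC)OCC)CC[C@@]3(O1)CC[C@H]4C3=C(CN(C)C(=O)OC(C)(C)C)C[C@H]4C(=O)OC(C)(C)C | intermediate
27 | dimethylphenylsilyl ketene acetal of the lactone (C15=C1 endocyclic) | C[Si](C)(c1ccccc1)OC1=C(CCC2(C(C)C)OCCO2)[C@@H](C(OCC)OCC)CC[C@@]3(O1)CC[C@H]4C3=C(CN(C)C(=O)OC(C)(C)C)C[C@H]4C(=O)OC(C)(C)C | intermediate (not isolated)
28 | dimethylphenylsilyl ester of 29 | CC(C)C1(CC[C@@]2(C(=O)O[Si](C)(C)c3ccccc3)[C@@H](C(OCC)OCC)CCC3=C4[C@H](CC3)[C@H](C(=O)OC(C)(C)C)C[C@@]42CN(C)C(=O)OC(C)(C)C)OCCO1 | intermediate (not isolated)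
29 | ring-B carboxylic acid (C16 and C14 cis to C13; C15O2H trans to C13) | CC(C)C1(CC[C@@]2(C(=O)O)[C@@H](C(OCC)OCC)CCC3=C4[C@H](CC3)[C@H](C(=O)OC(C)(C)C)C[C@@]42CN(C)C(=O)OC(C)(C)C)OCCO1 | intermediate
30 | primary alcohol from 29 (C15H2OH) | CC(C)C1(CC[C@@]2(CO)[C@@H](C(OCC)OCC)CCC3=C4[C@H](CC3)[C@H](C(=O)OC(C)(C)C)C[C@@]42CN(C)C(=O)OC(C)(C)C)OCCO1 | intermediate
31 | amino aldehyde: C13H2NHMe, C14HO, C18 ketone, C15H2OH, C9 CO2H | CC(C)C(=O)CC[C@@]1(CO)[C@@H](C=O)CCC2=C3[C@H](CC2)[C@H](C(=O)O)C[C@@]31CNC | intermediate (not isolated)
32 | amino acid δ-hydroxy ketone (rings A to D closed; the target plus water) | CC(C)C(=O)CC[C@@]1(CO)[C@@H]2CCC3=C4[C@H](CC3)[C@H](C(=O)O)C[C@@]41CN(C)C2 | intermediate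
33 | CNP0237695.1 | CC(C)C1=CC[C@@]2(CO1)[C@@H]1CCC3=C4[C@H](CC3)[C@H](C(=O)O)C[C@@]42CN(C)C1 | target

## Step count and least certain steps

Total: 19 steps. Longest linear sequence: 15 steps (1 to 6, 9 to 11, 14 to 19).

Step 16 (key step). The most likely failure is heterolysis of the tertiary, doubly allylic C5–O bond, or loss of the silyl group from the ketene acetal, before the boat [3,3] shift can occur; the hydrosilylation may also stall at the hindered alkylidene. The fallback sets out from 26 and returns at 29, and separates enolate formation from the rearrangement. Conjugate reduction with LiBH(s-Bu)3 (THF, −78 °C, proton quench) would give the saturated α-alkyl lactone F1. Kinetic deprotonation with KN(SiMe3)2 and silylation with TBSCl would give the isolable tert-butyldimethylsilyl ketene acetal F2. This can be rearranged in toluene, or the potassium enolate can be left to rearrange below room temperature, to give the silyl ester F3, which is hydrolysed to 29.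

Step 2. The diene may undergo a 1,5-hydrogen shift or dimerise, may add in a Michael sense without closing the ring, or the α-bromo enone may erode endo and enantioselectivity. The fallback sets out from 2 and 3 and returns at 4: a racemic cycloaddition with Me2AlCl, then resolution of the adduct on a chiral stationary phase, discarding the antipode F4.

Step 9. The basic Grignard reagent may enolise 10 (γ-deprotonation at C8 or C13) instead of adding, or may add from the wrong face of a nearly flat enone. The fallback sets out from 10 and returns at 17 and brings in the chain in two pieces. The small vinylmagnesium bromide with LaCl3·2LiCl would give the vinyl carbinol F5. Hydroboration of its vinyl group with 9-BBN would give the alkylborane F6. A B-alkyl Suzuki–Miyaura coupling of F6 with 11 (Pd(dppf)Cl2, K3PO4) would give the tertiary alcohol F7, which is acylated with acryloyl chloride to 17.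

Step 11. Hydrocupration of the β,β-disubstituted, α-branched C2 may be slow, or the facial preference may be low. The fallback sets out from 18 and returns at 19 without a new compound. The hydride conjugate addition is replaced by a chelate-controlled homogeneous hydrogenation (H2, Ru(OAc)2[(S)-BINAP], MeOH), in which the catalyst bound to the lactone carbonyl sets C2.

Step 19. The enol ether may hydrolyse back on work-up, the exocyclic isopropylidene isomer may form, or the acid may attack the tetrasubstituted alkene. The fallback sets out from 32 and returns at 33 in two stages. The hemiketal is trapped as the methyl ketal F8 (HC(OMe)3, MeOH, pyridinium tosylate), and methanol is then eliminated under non-protic conditions (TMSOTf, i-Pr2NEt, CH2Cl2, −20 °C).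

## Further compounds

F1 | step 16 | saturated α-alkyl spiro lactone (C1 unspecified) | O=C1C(CCC2(C(C)C)OCCO2)[C@@H](C(OCC)OCC)CC[C@@]3(O1)CC[C@H]4C3=C(CN(C)C(=O)OC(C)(C)C)C[C@H]4C(=O)OC(C)(C)C
F2 | step 16 | tert-butyldimethylsilyl ketene acetal of F1 | CC(C)(C)[Si](C)(C)OC1=C(CCC2(C(C)C)OCCO2)[C@@H](C(OCC)OCC)CC[C@@]3(O1)CC[C@H]4C3=C(CN(C)C(=O)OC(C)(C)C)C[C@H]4C(=O)OC(C)(C)C
F3 | step 16 | tert-butyldimethylsilyl ester of 29 | CC(C)C1(CC[C@@]2(C(=O)O[Si](C)(C)C(C)(C)C)[C@@H](C(OCC)OCC)CCC3=C4[C@H](CC3)[C@H](C(=O)OC(C)(C)C)C[C@@]42CN(C)C(=O)OC(C)(C)C)OCCO1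
F4 | step 2 | enantiomer of 4 (discarded) | O=C1CC[C@@H]2[C@@]1(Br)[C@H]1C[C@@H]2C(O[Si](C(C)C)(C(C)C)C(C)C)=C1
F5 | step 9 | C5 vinyl carbinol (OH anti to H10) | O[C@]1(C=C)CC[C@H]2C1=C(CN(C)C(=O)OC(C)(C)C)C[C@H]2C(=O)OC(C)(C)C
F6 | step 9 | B-alkyl-9-borabicyclo[3.3.1]nonane from F5 | O[C@]1(CCB2C3CCCC2CCC3)CC[C@H]2C1=C(CN(C)C(=O)OC(C)(C)C)C[C@H]2C(=O)OC(C)(C)C
F7 | step 9 | tertiary alcohol corresponding to alkoxide 16 | O[C@]1(CCC(=C)C(OCC)OCC)CC[C@H]2C1=C(CN(C)C(=O)OC(C)(C)C)C[C@H]2C(=O)OC(C)(C)C
F0 | step 11 | none | none
F8 | step 19 | methyl ketal of 32 (2-methoxy-2-isopropyltetrahydropyran form; ketal carbon unspecified) | CC(C)C1(OC)CC[C@@]2(CO1)[C@@H]1CCC3=C4[C@H](CC3)[C@H](C(=O)O)C[C@@]42CN(C)C1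
A1 | alternative 1 | divinyl metathesis substrate with rings A, C and D and the C1–C7 bond in place | CC(C)C1(CC[C@@]2(CO[Si](C)(C)C(C)(C)C)[C@H](C=C)CN(C)C[C@@]23C[C@@H](C(=O)OC)[C@H]4CCC(C=C)=C34)OCCO1
A2 | alternative 1 | cycloheptadiene with C3=C4 and C5=C6 | CC(C)C1(CC[C@@]2(CO[Si](C)(C)C(C)(C)C)[C@@H]3C=CC4=C5[C@H](CC4)[C@H](C(=O)OC)C[C@@]52CN(C)C3)OCCO1
A3 | alternative 2 | tricyclic ketone with C1 as carbonyl and rings B, C, D | O=C1CCCC2=C3[C@H](CC2)[C@H](C(=O)OC)C[C@H]13
A4 | alternative 2 | bridged amino ketone with C1 as carbonyl and ring A closed | O=C1[C@@H]2CCC3=C4[C@H](CC3)[C@H](C(=O)OC)C[C@@]41CN(C)C2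
A5 | alternative 3 | exocyclic methyl enol ether at C1 | COC=C1[C@@H]2CCC3=C4[C@H](CC3)[C@H](C(=O)OC)C[C@@]41CN(C)C2
A6 | alternative 3 | 2-methoxy spiro dihydropyran with methoxy on C15 | CC(C)C1=CC[C@@]2(C(OC)O1)[C@@H]1CCC3=C4[C@H](CC3)[C@H](C(=O)OC)C[C@@]42CN(C)C1
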